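**Retrosynthetic overview**

- The strategy rests on the 2,5-dioxabicyclo[2.2.1]heptane: one ether oxygen joins C3 and C6, the other joins C4 and C7, and C8 next to it carries bromine. Opened up, this is a C6 alcohol flanked by a 3,4-epoxide and a 7,8-epoxide, so the O–C3 and O–C7 bonds are both made in one acid-triggered epoxide-opening cascade; C8–Br then comes from the alcohol the cascade leaves at C8 (SN2, inversion).
- The cascade precursor comes from an E,E-dienynol by Sharpless (C7–C8) and Shi (C3–C4) epoxidation. The chain is grown from C8 to C1 by Wittig olefination (C7=C8), asymmetric propargylation (C5–C6) and hydrozirconation–iodination/Sonogashira coupling (C2–C3).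
- The dibrominated oxane (O, C9–C13) is made first from 5-(hydroxymethyl)furfural: asymmetric ethylation (C13), Achmatowicz ring expansion, silane reduction (C9), HBr conjugate addition (C10), ketone reduction and invertive bromination (C12).
- Ring order: oxane first; then, in the key step, the C3–C6 oxolane (ring 1) followed by the C4–C7 oxolane (ring 2).

Key step: step 17

Remark: atoms carry the numbers C1–C15 of the target chain throughout; the Achmatowicz hemiketal is handled as a mixture at its ketal carbon; for each catalytic asymmetric step the antipode named is the one expected to give the stated sense of induction.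

**Route**

Step 1
Reactants: 1 5-(hydroxymethyl)furfural
Product: 2 (5-formylfuran-2-yl)methyl 2,2-dimethylpropanoate
Conditions: PivCl, Et3N, DMAP (cat.), CH2Cl2, 0 °C → rt
Reagents that add atoms: pivaloyl chloride, CC(C)(C)C(Cl)=O
Why: acylation of the primary alcohol with an acid chloride; the pivalate should survive organozinc, acid, low-temperature hydride and bromination and is removed later by i-Bu2AlH.

Step 2
Reactants: 2 (5-formylfuran-2-yl)methyl 2,2-dimethylpropanoate; 3 diethylzinc
Product: 4 {5-[(1R)-1-hydroxypropyl]furan-2-yl}methyl 2,2-dimethylpropanoate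
Conditions: Et2Zn (hexane), (2R)-(+)-3-exo-morpholinoisoborneol (5 mol%), toluene, 0 °C; aq NH4Cl
Reagents that add atoms: none
Why: amino-alcohol-catalysed enantioselective addition of a dialkylzinc to an aldehyde; this ligand antipode should deliver ethyl to the Re face and set C13 (R), and the ester is inert to Et2Zn.

Step 3
Reactants: 4 {5-[(1R)-1-hydroxypropyl]furan-2-yl}methyl 2,2-dimethylpropanoate
Product: 5 [(6R)-6-ethyl-2-hydroxy-5-oxo-5,6-dihydro-2H-pyran-2-yl]methyl 2,2-dimethylpropanoate (mixture at the ketal carbon)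
Conditions: NBS, NaHCO3, NaOAc, THF–H2O (4:1), 0 °C
Reagents that add atoms: water, O
Why: Achmatowicz oxidative ring expansion of a 2-furyl carbinol; the carbinol oxygen becomes the ring oxygen, so C13 is carried over unchanged.

Step 4
Reactants: 5 [(6R)-6-ethyl-2-hydroxy-5-oxo-5,6-dihydro-2H-pyran-2-yl]methyl 2,2-dimethylpropanoate
Product: 6 [(2R,6R)-6-ethyl-5-oxo-5,6-dihydro-2H-pyran-2-yl]methyl 2,2-dimethylpropanoate
Conditions: Et3SiH, CF3CO2H, CH2Cl2, −40 → 0 °C
Reagents that add atoms: none
Why: ionic hydrogenation of the hemiketal through its oxocarbenium ion; hydride should add pseudo-axially, anti to the C13 ethyl group, giving the 2,6-cis ring and setting C9, while the enone is not reduced under these conditions.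

Step 5
Reactants: 6 [(2R,6R)-6-ethyl-5-oxo-5,6-dihydro-2H-pyran-2-yl]methyl 2,2-dimethylpropanoate
Product: 7 [(2S,3R,6R)-3-bromo-6-ethyl-5-oxooxan-2-yl]methyl 2,2-dimethylpropanoate
Conditions: HBr (33% in AcOH, 1.5 equiv), CH2Cl2, −20 → 0 °C; cold aq NaHCO3; crude product used at once
Reagents that add atoms: hydrogen bromide, Br
Why: conjugate hydrobromination of the enone; bromide should attack C10 anti to the adjacent C9 substituent, as nucleophiles do with 4-substituted cyclohexenones, and because the addition is reversible the adduct with equatorial bromine trans to the arm should accumulate (sets C10).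

Step 6
Reactants: 7 [(2S,3R,6R)-3-bromo-6-ethyl-5-oxooxan-2-yl]methyl 2,2-dimethylpropanoate
Product: 8 [(2S,3R,5R,6R)-3-bromo-6-ethyl-5-hydroxyoxan-2-yl]methyl 2,2-dimethylpropanoate
Conditions: LiBH(s-Bu)3 (L-Selectride), THF, −78 °C; aq NH4Cl at −78 °C
Reagents that add atoms: none
Why: bulky trialkylborohydride reduction of a ring ketone from the equatorial side should give the axial C12 alcohol cis to ethyl; at −78 °C hydride transfer should outrun loss of HBr, and the pivalate is untouched.

Step 7
Reactants: 8 [(2S,3R,5R,6R)-3-bromo-6-ethyl-5-hydroxyoxan-2-yl]methyl 2,2-dimethylpropanoate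
Product: 9 [(2S,3R,5S,6R)-3,5-dibromo-6-ethyloxan-2-yl]methyl 2,2-dimethylpropanoate
Conditions: CBr4, P(n-Oct)3, toluene, 70 °C
Reagents that add atoms: carbon tetrabromide, BrC(Br)(Br)Br
Why: Appel-type deoxybromination; bromide displaces the axial oxyphosphonium group from the equatorial side with inversion, giving the equatorial C12 bromide trans to ethyl.

Step 8
Reactants: 9 [(2S,3R,5S,6R)-3,5-dibromo-6-ethyloxan-2-yl]methyl 2,2-dimethylpropanoate
Product: 10 [(2S,3R,5S,6R)-3,5-dibromo-6-ethyloxan-2-yl]methanol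
Conditions: i-Bu2AlH (2.5 equiv), CH2Cl2, −78 °C; aq potassium sodium tartrate
Reagents that add atoms: none
Why: reductive cleavage of the pivalate by an aluminium hydride at low temperature, which leaves secondary alkyl bromides alone and avoids the basic conditions that could eliminate HBr.

Step 9
Reactants: 10 [(2S,3R,5S,6R)-3,5-dibromo-6-ethyloxan-2-yl]methanol; 11 (triphenylphosphoranylidene)acetaldehyde
Product: 13 (2E)-3-[(2S,3R,5S,6R)-3,5-dibromo-6-ethyloxan-2-yl]prop-2-enal, via dibromo-oxane carbaldehyde 12 (not isolated)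
Conditions: Dess–Martin periodinane, NaHCO3, CH2Cl2, 0 °C → rt; filtration through Celite; then 11, toluene, rt → 45 °C
Reagents that add atoms: none
Why: buffered Dess–Martin oxidation followed at once by Wittig olefination with the stabilised formyl ylide, which gives the E-enal; no base is present, and the equatorial C10–Br bond is poorly aligned with the C9–H bond, so the α-alkoxy β-bromo aldehyde should neither epimerise nor lose HBr.

Step 10
Reactants: 13 (2E)-3-[(2S,3R,5S,6R)-3,5-dibromo-6-ethyloxan-2-yl]prop-2-enal; 14 allenylboronic acid pinacol ester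
Product: 15 (1E,3R)-1-[(2S,3R,5S,6R)-3,5-dibromo-6-ethyloxan-2-yl]hex-1-en-5-yn-3-ol
Conditions: (R)-3,3′-bis(2,4,6-triisopropylphenyl)-1,1′-binaphthyl-2,2′-diyl hydrogen phosphate (10 mol%), 4 Å MS, toluene, 0 °C → rt
Reagents that add atoms: none
Why: chiral-phosphoric-acid-catalysed propargylboration of the aldehyde through a six-membered SE2′ transition state; the catalyst should direct addition to the Re face and set C6 (R) under catalyst control, with 1,2-addition only.

Step 11
Reactants: 15 (1E,3R)-1-[(2S,3R,5S,6R)-3,5-dibromo-6-ethyloxan-2-yl]hex-1-en-5-yn-3-ol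
Product: 17 (1E,3R,5E)-1-[(2S,3R,5S,6R)-3,5-dibromo-6-ethyloxan-2-yl]-6-iodohexa-1,5-dien-3-ol, via alkenylzirconocene chloride 16 (not isolated)
Conditions: Cp2Zr(H)Cl (2.4 equiv), THF, 0 °C → rt; then I2, THF, −20 °C
Reagents that add atoms: iodine, II
Why: syn hydrozirconation of the terminal alkyne with zirconium at the terminal carbon, then iodinolysis with retention, gives the E-vinyl iodide; one equivalent of hydride is used up by the hydroxyl, and the internal alkene and alkyl bromides should not react.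

Step 12
Reactants: 17 (1E,3R,5E)-1-[(2S,3R,5S,6R)-3,5-dibromo-6-ethyloxan-2-yl]-6-iodohexa-1,5-dien-3-ol; 18 ethynyltrimethylsilane
Product: 19 (1E,3R,5E)-1-[(2S,3R,5S,6R)-3,5-dibromo-6-ethyloxan-2-yl]-8-(trimethylsilyl)octa-1,5-dien-7-yn-3-ol
Conditions: PdCl2(PPh3)2 (3 mol%), CuI (6 mol%), i-Pr2NH, THF, rt
Reagents that add atoms: none
Why: Sonogashira coupling of the vinyl iodide with retention of the E geometry; secondary alkyl bromides do not add to zerovalent palladium at room temperature.

Step 13
Reactants: 19 (1E,3R,5E)-1-[(2S,3R,5S,6R)-3,5-dibromo-6-ethyloxan-2-yl]-8-(trimethylsilyl)octa-1,5-dien-7-yn-3-ol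
Product: 20 (3E,6R,7R,8S,9S,10R,12S,13R)-10,12-dibromo-7,8:9,13-diepoxy-1-(trimethylsilyl)pentadec-3-en-1-yn-6-ol
Conditions: Ti(OiPr)4 (1.0 equiv), D-(−)-diisopropyl tartrate (1.2 equiv), t-BuOOH (decane), 4 Å MS, CH2Cl2, −20 °C
Reagents that add atoms: tert-butyl hydroperoxide, CC(C)(C)OO
Why: Sharpless asymmetric epoxidation of a secondary E-allylic alcohol in its fast-reacting (matched) pairing with D-(−)-tartrate should give the anti (erythro) epoxy alcohol and set C7 (R) and C8 (S); the homoallylic, electron-poor enyne alkene should not react.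

Step 14
Reactants: 20 (3E,6R,7R,8S,9S,10R,12S,13R)-10,12-dibromo-7,8:9,13-diepoxy-1-(trimethylsilyl)pentadec-3-en-1-yn-6-ol
Product: 21 6-O-triethylsilyl ether of 20 (configuration unchanged)
Conditions: Et3SiCl, imidazole, CH2Cl2, 0 °C
Reagents that add atoms: chlorotriethylsilane, CC[Si](Cl)(CC)CC
Why: silylation of the secondary alcohol under non-acidic conditions; it blocks Payne rearrangement and premature cyclisation during the basic epoxidation that follows.

Step 15
Reactants: 21 6-O-triethylsilyl ether of 20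
Product: 22 (3R,4R)-3,4-epoxide of 21 (3,4:7,8-bis-epoxide, silyl groups in place)
Conditions: 1,2:4,5-di-O-isopropylidene-β-D-erythro-2,3-hexodiulo-2,6-pyranose (D-fructose-derived Shi ketone, 0.5 equiv), 2KHSO5·KHSO4·K2SO4, K2CO3, Bu4NHSO4, aq Na2B4O7 buffer, MeCN–(MeO)2CH2–H2O, 0 °C
Reagents that add atoms: potassium peroxymonosulfate, [K+].[O-]S(=O)(=O)OO
Why: Shi epoxidation of the E-enyne by the chiral dioxirane through the spiro transition state should give the (3R,4R)-epoxide under reagent control, as with other trans-disubstituted alkenes; the alkyne is not oxidised.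

Step 16
Reactants: 22 (3R,4R)-3,4-epoxide of 21
Product: 23 (3R,4R,6R,7R,8S,9S,10R,12S,13R)-10,12-dibromo-3,4:7,8:9,13-triepoxypentadec-1-yn-6-ol
Conditions: Bu4NF (2.5 equiv), AcOH (2.5 equiv), THF, 0 °C → rt
Reagents that add atoms: none
Why: fluoride cleaves the O–Si and alkynyl C–Si bonds; the acetic acid buffer keeps alkoxide and acetylide protonated, so neither Payne rearrangement nor epoxide opening should occur.

Step 17
Reactants: 23 (3R,4R,6R,7R,8S,9S,10R,12S,13R)-10,12-dibromo-3,4:7,8:9,13-triepoxypentadec-1-yn-6-ol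
Product: 25 (3S,4R,6R,7R,8S,9S,10R,12S,13R)-10,12-dibromo-3,6:4,7:9,13-triepoxypentadec-1-yn-8-ol, via hydroxy-oxolane epoxide 24 (not isolated)
Conditions: camphorsulfonic acid (0.2 equiv), 4 Å MS, CH2Cl2 (0.01 M), 0 °C → rt
Reagents that add atoms: none
Why: Proposed new method: the acid activates the 3,4-epoxide and the C6 hydroxyl opens it at the propargylic carbon C3 with inversion, closing the C3–C4–C5–C6 oxolane (ring 1) in a 5-endo mode; this is forced because the alternative is an oxetane, is helped by the alkynyl group, and has its closest precedent in the acid-catalysed cyclisation of trans-3,4-epoxy alcohols to 3-hydroxyoxolanes. The C4 hydroxyl set free sits cis to the C6 side chain and opens the activated 7,8-epoxide at C7 from the rear in a 5-exo mode, closing the C4–C5–C6–C7 oxolane (ring 2) and completing the 2,5-dioxabicyclo[2.2.1]heptane; the nearest known reactions are the 5-exo steps of polyepoxide cascades and the alkoxide closures of this bicycle in bridged nucleosides. C3 and C7 arise by stereospecific inversion of the epoxide carbons and C4 and C8 keep their C–O bonds, so the Shi and Sharpless epoxidations control all four centres, with the ethynyl group exo and C8 endo. The step needs attack at C3 rather than C4 in the first closure and at C7 rather than C8 in the second (6-endo attack would give a dioxabicyclo[3.2.1]octane); the first is secured by ring strain and propargylic activation, the second by the exo trajectory and by steric and inductive shielding of C8 by the neighbouring brominated oxane carbon C9. As a tandem that builds this bicycle the reaction has no direct precedent.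

Step 18
Reactants: 25 (3S,4R,6R,7R,8S,9S,10R,12S,13R)-10,12-dibromo-3,6:4,7:9,13-triepoxypentadec-1-yn-8-ol
Product: 27 (3S,4R,6R,7S,8R,9R,10R,12S,13R)-8,10,12-tribromo-3,6:4,7:9,13-triepoxypentadec-1-yne (CNP0139964.2), via C8 triflate 26 (not isolated)
Conditions: (CF3SO2)2O, 2,6-lutidine, CH2Cl2, −78 °C; then Bu4NBr, toluene, −20 °C → rt
Reagents that add atoms: tetrabutylammonium bromide, CCCC[N+](CCCC)(CCCC)CCCC.[Br-]
Why: triflation followed by SN2 displacement with bromide in a non-polar medium inverts C8; the two flanking C–O bonds disfavour ionisation, as in halide displacements of secondary carbohydrate triflates.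

**Compound list**

1 | 5-(hydroxymethyl)furfural | O=Cc1ccc(CO)o1 | starting material
2 | (5-formylfuran-2-yl)methyl 2,2-dimethylpropanoate | O=Cc1ccc(COC(=O)C(C)(C)C)o1 | intermediate
3 | diethylzinc | CC[Zn]CC | starting material
4 | {5-[(1R)-1-hydroxypropyl]furan-2-yl}methyl 2,2-dimethylpropanoate | CC[C@@H](O)c1ccc(COC(=O)C(C)(C)C)o1 | intermediate
5 | [(6R)-6-ethyl-2-hydroxy-5-oxo-5,6-dihydro-2H-pyran-2-yl]methyl 2,2-dimethylpropanoate (ketal carbon a mixture) | CC[C@H]1OC(O)(COC(=O)C(C)(C)C)C=CC1=O | intermediate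
6 | [(2R,6R)-6-ethyl-5-oxo-5,6-dihydro-2H-pyran-2-yl]methyl 2,2-dimethylpropanoate | CC(C)(C)C(=O)OC[C@@H]1O[C@H](CC)C(=O)C=C1 | intermediate
7 | [(2S,3R,6R)-3-bromo-6-ethyl-5-oxooxan-2-yl]methyl 2,2-dimethylpropanoate | CC(C)(C)C(=O)OC[C@@H]1O[C@H](CC)C(=O)C[C@H]1Br | intermediate
8 | [(2S,3R,5R,6R)-3-bromo-6-ethyl-5-hydroxyoxan-2-yl]methyl 2,2-dimethylpropanoate | CC(C)(C)C(=O)OC[C@@H]1O[C@H](CC)[C@H](O)C[C@H]1Br | intermediate
9 | [(2S,3R,5S,6R)-3,5-dibromo-6-ethyloxan-2-yl]methyl 2,2-dimethylpropanoate | CC(C)(C)C(=O)OC[C@@H]1O[C@H](CC)[C@@H](Br)C[C@H]1Br | intermediate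
10 | [(2S,3R,5S,6R)-3,5-dibromo-6-ethyloxan-2-yl]methanol | OC[C@@H]1O[C@H](CC)[C@@H](Br)C[C@H]1Br | intermediate
11 | (triphenylphosphoranylidene)acetaldehyde | O=CC=P(c1ccccc1)(c1ccccc1)c1ccccc1 | starting material
12 | (2S,3R,5S,6R)-3,5-dibromo-6-ethyloxane-2-carbaldehyde | O=C[C@@H]1O[C@H](CC)[C@@H](Br)C[C@H]1Br | intermediate
13 | (2E)-3-[(2S,3R,5S,6R)-3,5-dibromo-6-ethyloxan-2-yl]prop-2-enal | O=C/C=C/[C@@H]1O[C@H](CC)[C@@H](Br)C[C@H]1Br | intermediate
14 | allenylboronic acid pinacol ester | C=C=CB1OC(C)(C)C(C)(C)O1 | starting material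
15 | (1E,3R)-1-[(2S,3R,5S,6R)-3,5-dibromo-6-ethyloxan-2-yl]hex-1-en-5-yn-3-ol | C#CC[C@@H](O)/C=C/[C@@H]1O[C@H](CC)[C@@H](Br)C[C@H]1Br | intermediate
16 | E-alkenylzirconocene chloride of 15, hydroxyl as its zirconocene chloride alkoxide | Cl[Zr](/C=C/C[C@@H](O[Zr](Cl)(C2C=CC=C2)C2C=CC=C2)/C=C/[C@@H]1O[C@H](CC)[C@@H](Br)C[C@H]1Br)(C2C=CC=C2)C2C=CC=C2 | intermediate
17 | (1E,3R,5E)-1-[(2S,3R,5S,6R)-3,5-dibromo-6-ethyloxan-2-yl]-6-iodohexa-1,5-dien-3-ol | I/C=C/C[C@@H](O)/C=C/[C@@H]1O[C@H](CC)[C@@H](Br)C[C@H]1Br | intermediate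
18 | ethynyltrimethylsilane | C#C[Si](C)(C)C | starting material
19 | (1E,3R,5E)-1-[(2S,3R,5S,6R)-3,5-dibromo-6-ethyloxan-2-yl]-8-(trimethylsilyl)octa-1,5-dien-7-yn-3-ol | C[Si](C)(C)C#C/C=C/C[C@@H](O)/C=C/[C@@H]1O[C@H](CC)[C@@H](Br)C[C@H]1Br | intermediate
20 | (3E,6R,7R,8S,9S,10R,12S,13R)-10,12-dibromo-7,8:9,13-diepoxy-1-(trimethylsilyl)pentadec-3-en-1-yn-6-ol | C[Si](C)(C)C#C/C=C/C[C@@H](O)[C@H]1O[C@@H]1[C@@H]2O[C@H](CC)[C@@H](Br)C[C@H]2Br | intermediate
21 | 6-O-triethylsilyl ether of 20 | C[Si](C)(C)C#C/C=C/C[C@@H](O[Si](CC)(CC)CC)[C@H]1O[C@@H]1[C@@H]2O[C@H](CC)[C@@H](Br)C[C@H]2Br | intermediate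
22 | (3R,4R)-3,4-epoxide of 21 | C[Si](C)(C)C#C[C@H]1O[C@@H]1C[C@@H](O[Si](CC)(CC)CC)[C@H]2O[C@@H]2[C@@H]3O[C@H](CC)[C@@H](Br)C[C@H]3Br | intermediate
23 | (3R,4R,6R,7R,8S,9S,10R,12S,13R)-10,12-dibromo-3,4:7,8:9,13-triepoxypentadec-1-yn-6-ol | C#C[C@H]1O[C@@H]1C[C@@H](O)[C@H]2O[C@@H]2[C@@H]3O[C@H](CC)[C@@H](Br)C[C@H]3Br | intermediate
24 | (3S,4R,6R,7R,8S,9S,10R,12S,13R)-10,12-dibromo-3,6:7,8:9,13-triepoxypentadec-1-yn-4-ol (2-ethynyl-3-hydroxyoxolane with the 7,8-epoxide intact) | C#C[C@@H]1O[C@H](C[C@H]1O)[C@H]2O[C@@H]2[C@@H]3O[C@H](CC)[C@@H](Br)C[C@H]3Br | intermediate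
25 | (3S,4R,6R,7R,8S,9S,10R,12S,13R)-10,12-dibromo-3,6:4,7:9,13-triepoxypentadec-1-yn-8-ol | C#C[C@@H]1O[C@@H]2C[C@H]1O[C@@H]2[C@H](O)[C@@H]3O[C@H](CC)[C@@H](Br)C[C@H]3Br | intermediate
26 | 8-O-trifluoromethanesulfonate of 25 | C#C[C@@H]1O[C@@H]2C[C@H]1O[C@@H]2[C@H](OS(=O)(=O)C(F)(F)F)[C@@H]3O[C@H](CC)[C@@H](Br)C[C@H]3Br | intermediate
27 | (3S,4R,6R,7S,8R,9R,10R,12S,13R)-8,10,12-tribromo-3,6:4,7:9,13-triepoxypentadec-1-yne (CNP0139964.2) | C#C[C@@H]1O[C@@H]2C[C@H]1O[C@@H]2[C@@H](Br)[C@@H]1O[C@H](CC)[C@@H](Br)C[C@H]1Br | target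

**Step count**

Total: 18 steps. Longest linear sequence: 18 steps (1 → 27); the route is fully linear.

**Steps most likely to fail**

1. Step 17 (the labelled step). After ring 1 has formed, the strained bridged transition state may let the acid open the 7,8-epoxide at C8 (6-endo) or with an outside nucleophile instead of at C7, or the sequence may stall. Fallback: give up the tandem and close the two rings separately by known reactions. It sets out from 23: pyridinium p-toluenesulfonate in CH2Cl2 at 0 °C should carry out only the acid-catalysed 5-endo closure of the 3,4-epoxy alcohol, and hydroxy-oxolane epoxide 24 is isolated. Its C4 alkoxide (NaH, THF, 0 °C → rt) then opens the 7,8-epoxide in the strictly 5-exo mode of base-mediated epoxy-alcohol cyclisations, the same alkoxide closure that forms 2,5-dioxabicyclo[2.2.1]heptanes in bridged nucleosides. The all-equatorial ring bromides have no antiperiplanar hydrogen and should survive. The fallback comes back to the route at 25 and makes no compound outside the list (F0).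

2. Step 18. At the doubly branched C8, flanked by two oxygenated carbons, elimination of the triflate toward C7 or C9, or ionisation assisted by an ether oxygen (retention or skeletal rearrangement), may outrun direct SN2. Fallback: make no sulfonate ester; treat 25 with CBr4 and P(n-Oct)3 in toluene at 70 °C (Appel-type deoxybromination), where the oxyphosphonium ion and bromide form as a tight ion pair in a non-ionising medium and collapse with inversion. It sets out from 25, comes back at 27 and makes no compound outside the list (F0).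

3. Step 5 (with step 6). Facial selectivity of bromide addition at C10 may be poor, and the β-bromo ketone may lose HBr again before or during reduction. Fallback: set both ring bromides by the same pair of substrate-controlled operations (bulky hydride to the axial alcohol, then invertive bromination), one carbon at a time. It sets out from 6 and comes back at 9:
   - nucleophilic epoxidation (t-BuOOH, DBU, CH2Cl2) anti to the ring substituents gives the trans-epoxy ketone F1;
   - SmI2 (THF–MeOH, −90 °C) cleaves the C11–O bond to the C10 β-hydroxy ketone F2;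
   - t-BuMe2SiOSO2CF3 and 2,6-lutidine give the silyl ether F3;
   - LiBH(s-Bu)3 at −78 °C gives the axial C12 alcohol F4;
   - CBr4 and P(n-Oct)3 give the equatorial C12 bromide F5;
   - HF·pyridine frees the C10 alcohol F6;
   - Dess–Martin periodinane gives the C10 ketone F7;
   - LiBH(s-Bu)3 at −78 °C gives the axial C10 alcohol F8;
   - CBr4 and P(n-Oct)3 then invert C10 and deliver 9.

**Further compounds**

F0 | step 17 | none | none
F0 | step 18 | none | none
F1 | step 5 | 10,11-epoxy ketone of 6, epoxide oxygen anti to the C9 arm and the C13 ethyl group | CC(C)(C)C(=O)OC[C@@H]1O[C@H](CC)C(=O)[C@H]2O[C@@H]12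
F2 | step 5 | C10 β-hydroxy ketone, hydroxyl trans to the C9 arm | CC(C)(C)C(=O)OC[C@@H]1O[C@H](CC)C(=O)C[C@H]1O
F3 | step 5 | tert-butyldimethylsilyl ether of F2 | CC(C)(C)C(=O)OC[C@@H]1O[C@H](CC)C(=O)C[C@H]1O[Si](C)(C)C(C)(C)C
F4 | step 5 | axial C12 alcohol (cis to ethyl) from F3 | CC(C)(C)C(=O)OC[C@@H]1O[C@H](CC)[C@H](O)C[C@H]1O[Si](C)(C)C(C)(C)C
F5 | step 5 | equatorial C12 bromide (trans to ethyl), C10 silyl ether | CC(C)(C)C(=O)OC[C@@H]1O[C@H](CC)[C@@H](Br)C[C@H]1O[Si](C)(C)C(C)(C)C
F6 | step 5 | C12 bromide with free equatorial C10 alcohol | CC(C)(C)C(=O)OC[C@@H]1O[C@H](CC)[C@@H](Br)C[C@H]1O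
F7 | step 5 | C10 ketone of the C12 bromide | CC(C)(C)C(=O)OC[C@@H]1O[C@H](CC)[C@@H](Br)CC1=O
F8 | step 5 | axial C10 alcohol (cis to the C9 arm) of the C12 bromide | CC(C)(C)C(=O)OC[C@@H]1O[C@H](CC)[C@@H](Br)C[C@@H]1O
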